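**Plan**

- Retrosynthesis (labdane numbering): the C3 carbinol and the C9 benzoate are set last. Ring B is cut at C8–C9, giving a ring-A diketone with a (Z)-alkenyl iodide arm on C5 and the C9 ketone on C10. The side chain is cut at C11–C12, and ring A at C4–C5 and C1–C10 ([4+2]).
- Forward: ring A comes from a catalytic enantioselective Diels–Alder reaction of a 2-siloxydiene with an (E)-α-methyl enal. The C4 gem-dimethyl group follows by α′-methylation of the derived enone. The C9 methyl ketone is alkylated at C11 with the C12–C16 bromo-enoate, an iodo-olefination builds C7=C8–I, and ring B closes last by a Ni/Cr-mediated alkenyl–ketone coupling.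
- Enabling feature: C9 is a tertiary allylic carbinol of ring B, bonded to C8 of the C7=C8 alkene and to quaternary C10. A C9 ketone (enolisable only toward C11) and a Z C8–I bond, linked through C7–C6–C5–C10, are therefore set up for a six-membered closure that also fixes the alkene position.
- Stereochemistry: C5 and C10 come from the cycloaddition (absolute sense from the catalyst, relative sense from the E geometry). C9 is set in the ring closure under control of C10 and the ring-A chair. C3 is set by axial hydride delivery to the trans-decalin ketone, 13E comes from the bromo-enoate, and the 7,8-alkene from the Z iodide.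

Key step: step 15

Remark: positions are given in labdane numbering (C1–C10 decalin, C11–C16 side chain, C17 on C8, C20 on C10).
Assumption: the (R)-oxazaborolidinium catalyst is taken to give the (1S,6S) adduct 6; if the sense of induction with this trisubstituted enal proves opposite, the (S)-catalyst is used with no other change.

Step 1
Reactants: 1 but-3-en-2-one
Product: 2 2-(triisopropylsilyloxy)buta-1,3-diene
Conditions: iPr3SiOSO2CF3, Et3N, Et2O, 0 °C → rt
Reagents that add atoms: triisopropylsilyl trifluoromethanesulfonate, CC(C)[Si](OS(=O)(=O)C(F)(F)F)(C(C)C)C(C)C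
Why: Silyl enol ether formation by soft enolisation of the methyl ketone should O-silylate its only enolisable side and give the 2-siloxy-1,3-diene.

Step 2
Reactants: 3 3-(tert-butyldimethylsilyloxy)propanal; 4 2-(triphenylphosphoranylidene)propanal
Product: 5 (E)-5-(tert-butyldimethylsilyloxy)-2-methylpent-2-enal
Conditions: toluene, 80 °C
Reagents that add atoms: none
Why: Wittig olefination with a stabilised formyl ylide should give the (E)-trisubstituted enal, the geometry that later fixes the C5/C10 relationship.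

Step 3
Reactants: 5 (E)-5-(tert-butyldimethylsilyloxy)-2-methylpent-2-enal; 2 2-(triisopropylsilyloxy)buta-1,3-diene
Product: 6 (1S,6S)-6-[2-(tert-butyldimethylsilyloxy)ethyl]-1-methyl-4-(triisopropylsilyloxy)cyclohex-3-ene-1-carbaldehyde
Conditions: (R)-3,3-diphenyl-1-(2-methylphenyl)tetrahydro-1H,3H-pyrrolo[1,2-c][1,3,2]oxazaborole (0.2 equiv), HN(SO2CF3)2 (0.2 equiv), CH2Cl2, −78 → −40 °C
Reagents that add atoms: none
Why: In this chiral oxazaborolidinium-catalysed Diels–Alder reaction the siloxy-activated diene terminus bonds to the enal β-carbon (para orientation), the suprafacial addition carries the E geometry into the trans relationship of the C5 arm and the C10 formyl group (C10 methyl cis to the arm), and the catalyst shields one enal face so that C5 and C10 should both be set as S.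

Step 4
Reactants: 6 (1S,6S)-6-[2-(tert-butyldimethylsilyloxy)ethyl]-1-methyl-4-(triisopropylsilyloxy)cyclohex-3-ene-1-carbaldehyde
Product: 7 tert-butyl(2-{(1S,6R)-6-ethenyl-6-methyl-3-(triisopropylsilyloxy)cyclohex-3-en-1-yl}ethoxy)dimethylsilane
Conditions: Ph3PCH3Br, KOtBu, THF, 0 °C → rt
Reagents that add atoms: methyltriphenylphosphonium bromide, C[P+](c1ccccc1)(c1ccccc1)c1ccccc1.[Br-]
Why: Wittig methylenation of the non-enolisable neopentylic aldehyde turns C9 into a vinyl group that is inert to the base of step 6 and serves as a latent methyl ketone, while both silyl groups stay in place.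

Step 5
Reactants: 7 tert-butyl(2-{(1S,6R)-6-ethenyl-6-methyl-3-(triisopropylsilyloxy)cyclohex-3-en-1-yl}ethoxy)dimethylsilane
Product: 8 (4R,5S)-5-[2-(tert-butyldimethylsilyloxy)ethyl]-4-ethenyl-4-methylcyclohex-2-en-1-one
Conditions: Pd(OAc)2 (1.1 equiv), MeCN, 40 °C
Reagents that add atoms: none
Why: In this Saegusa–Ito oxidation divalent palladium adds to the regiodefined silyl enol ether at C2 and β-hydride elimination toward C1 gives the C1=C2 enone, which leaves C4 as the only enolisable position of ring A.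

Step 6
Reactants: 8 (4R,5S)-5-[2-(tert-butyldimethylsilyloxy)ethyl]-4-ethenyl-4-methylcyclohex-2-en-1-one
Product: 10 (4S,5R)-5-[2-(tert-butyldimethylsilyloxy)ethyl]-4-ethenyl-4,6,6-trimethylcyclohex-2-en-1-one, via monomethyl enone 9 (not isolated)
Conditions: LiN(iPr)2 (1.1 equiv), THF, −78 °C; MeI, −78 → 0 °C; the same cycle once more in the same flask
Reagents that add atoms: iodomethane, CI
Why: In this α′-alkylation of a cyclohexenone the base can deprotonate only at C4 (C10 is quaternary, so there is no γ-hydrogen), and two deprotonation/methylation cycles should build the C4 gem-dimethyl group without any regiochemical choice.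

Step 7
Reactants: 10 (4S,5R)-5-[2-(tert-butyldimethylsilyloxy)ethyl]-4-ethenyl-4,6,6-trimethylcyclohex-2-en-1-one
Product: 11 (4S,5S)-4-acetyl-5-[2-(tert-butyldimethylsilyloxy)ethyl]-4,6,6-trimethylcyclohex-2-en-1-one
Conditions: PdCl2 (0.1 equiv), CuCl (1 equiv), O2 (1 atm), DMF/H2O 7:1, rt
Reagents that add atoms: water, O
Why: Wacker–Tsuji oxidation by Markovnikov hydroxypalladation of the terminal vinyl group should give the C9 methyl ketone (its methyl is C11), while the electron-poor enone alkene does not react.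

Step 8
Reactants: 12 3-methylbut-2-enoic acid; 13 2-(trimethylsilyl)ethanol
Product: 14 2-(trimethylsilyl)ethyl 3-methylbut-2-enoate
Conditions: N,N'-dicyclohexylcarbodiimide, 4-(dimethylamino)pyridine (cat.), CH2Cl2, 0 °C → rt
Reagents that add atoms: none
Why: Steglich esterification installs the fluoride-labile 2-(trimethylsilyl)ethyl ester, which can later be removed without touching a benzoate.

Step 9
Reactants: 14 2-(trimethylsilyl)ethyl 3-methylbut-2-enoate
Product: 15 2-(trimethylsilyl)ethyl (E)-4-bromo-3-methylbut-2-enoate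
Conditions: N-bromosuccinimide, 2,2'-azobis(2-methylpropionitrile) (cat.), PhCF3, reflux; chromatography
Reagents that add atoms: N-bromosuccinimide, O=C1CCC(=O)N1Br
Why: Wohl–Ziegler allylic bromination at a γ-methyl group of the senecioate should give the 4-bromide, from which the (E)-isomer carrying the 13E geometry of the target is separated by chromatography.

Step 10
Reactants: 11 (4S,5S)-4-acetyl-5-[2-(tert-butyldimethylsilyloxy)ethyl]-4,6,6-trimethylcyclohex-2-en-1-one; 15 2-(trimethylsilyl)ethyl (E)-4-bromo-3-methylbut-2-enoate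
Product: 17 2-(trimethylsilyl)ethyl (E)-6-[(1S,6S)-6-[2-(tert-butyldimethylsilyloxy)ethyl]-1,5,5-trimethyl-4-oxocyclohex-2-en-1-yl]-3-methyl-6-oxohex-2-enoate, via lithium enolate 16 (not isolated)
Conditions: LiN(SiMe3)2 (1.05 equiv), THF, −78 °C; then 15, DMPU, −78 → −30 °C
Reagents that add atoms: none
Why: In this ketone enolate alkylation (SN2 at the primary allylic bromide) ring A has no enolisable hydrogen because C4 and C10 are quaternary, so the base can form only the C11 enolate, which joins C11 to C12 and brings in C12–C16 with the E-enoate intact.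

Step 11
Reactants: 17 2-(trimethylsilyl)ethyl (E)-6-[(1S,6S)-6-[2-(tert-butyldimethylsilyloxy)ethyl]-1,5,5-trimethyl-4-oxocyclohex-2-en-1-yl]-3-methyl-6-oxohex-2-enoate
Product: 18 2-(trimethylsilyl)ethyl (E)-6-[(1S,2S)-2-[2-(tert-butyldimethylsilyloxy)ethyl]-1,3,3-trimethyl-4-oxocyclohexyl]-3-methyl-6-oxohex-2-enoate
Conditions: H2 (1 atm), RhCl(PPh3)3 (0.05 equiv), toluene/EtOH, rt
Reagents that add atoms: none
Why: Homogeneous hydrogenation with RhCl(PPh3)3 should reduce the disubstituted C1=C2 enone alkene and leave the trisubstituted conjugated C13=C14 bond alone, as in the selective saturation of the 1,2-bond of steroidal 1,4-dien-3-ones.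

Step 12
Reactants: 18 2-(trimethylsilyl)ethyl (E)-6-[(1S,2S)-2-[2-(tert-butyldimethylsilyloxy)ethyl]-1,3,3-trimethyl-4-oxocyclohexyl]-3-methyl-6-oxohex-2-enoate
Product: 19 2-(trimethylsilyl)ethyl (E)-6-[(1S,2S)-2-(2-hydroxyethyl)-1,3,3-trimethyl-4-oxocyclohexyl]-3-methyl-6-oxohex-2-enoate
Conditions: HF·pyridine, pyridine, THF, 0 °C → rt
Reagents that add atoms: none
Why: Cleavage of the primary silyl ether with buffered hydrogen fluoride should spare the 2-(trimethylsilyl)ethyl ester, which naked fluoride would cleave.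

Step 13
Reactants: 19 2-(trimethylsilyl)ethyl (E)-6-[(1S,2S)-2-(2-hydroxyethyl)-1,3,3-trimethyl-4-oxocyclohexyl]-3-methyl-6-oxohex-2-enoate
Product: 20 2-(trimethylsilyl)ethyl (E)-3-methyl-6-oxo-6-[(1S,2S)-1,3,3-trimethyl-4-oxo-2-(2-oxoethyl)cyclohexyl]hex-2-enoate
Conditions: Dess–Martin periodinane, pyridine, CH2Cl2, 0 °C → rt; used at once
Reagents that add atoms: none
Why: Dess–Martin oxidation under buffered, non-basic conditions should give the C7 aldehyde without aldol reaction toward the 1,5-related C9 ketone.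

Step 14
Reactants: 20 2-(trimethylsilyl)ethyl (E)-3-methyl-6-oxo-6-[(1S,2S)-1,3,3-trimethyl-4-oxo-2-(2-oxoethyl)cyclohexyl]hex-2-enoate
Product: 21 2-(trimethylsilyl)ethyl (E)-6-[(1S,2S)-2-[(Z)-3-iodobut-2-en-1-yl]-1,3,3-trimethyl-4-oxocyclohexyl]-3-methyl-6-oxohex-2-enoate
Conditions: EtPPh3I, n-BuLi, THF, 0 °C; I2, −78 °C; NaN(SiMe3)2, −78 → −20 °C; then 20, −78 °C
Reagents that add atoms: ethyltriphenylphosphonium iodide, CC[P+](c1ccccc1)(c1ccccc1)c1ccccc1.[I-]; iodine, II
Why: In this Stork–Zhao-type iodo-olefination the unstabilised ylide Ph3P=C(I)CH3 should react only with the aldehyde (both ketones are flanked by quaternary carbons) and give the (Z)-2-iodoalk-2-ene under kinetic control, so that C8 carries iodine cis to C6.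

Step 15
Reactants: 21 2-(trimethylsilyl)ethyl (E)-6-[(1S,2S)-2-[(Z)-3-iodobut-2-en-1-yl]-1,3,3-trimethyl-4-oxocyclohexyl]-3-methyl-6-oxohex-2-enoate
Product: 23 2-(trimethylsilyl)ethyl (13E)-9α-hydroxy-3-oxolabda-7,13-dien-15-oate [(5R,9R,10S)], via alkenylchromium 22 (not isolated)
Conditions: CrCl2 (10 equiv), NiCl2 (0.05 equiv), degassed DMSO, rt → 50 °C, high dilution
Reagents that add atoms: none
Why: Zerovalent nickel (from NiCl2 and CrCl2) inserts into the C8–I bond and hands the alkenyl group, with retention of the Z geometry, to trivalent chromium; the non-basic alkenylchromium 22 then adds to the C9 ketone, forming the C8–C9 bond and the chromium alkoxide of 23. The closest known reaction type is the intramolecular Nozaki–Hiyama–Kishi alkenylation of a carbonyl group, here with a ketone as acceptor. Ring B closes in the 6-exo-trig mode (C8 attacks the carbonyl carbon, the C=O bond stays outside the new ring), and only the Z iodide, in which C6 and the metal are cis, lets C8 reach C9 and fixes the alkene at C7=C8. The new stereocentre C9 is controlled by quaternary C10 and the chair of ring A: in the trans-decalin-like half-chair transition state C8 approaches anti to the C10–C1 bond and the C11 chain lies next to the small C10 methyl group and not next to C5, so the oxygen should end pseudoaxial (α, anti to the angular methyl) and the side chain equatorial (β), which is 9R. The step needs chemoselectivity for the C9 ketone over the C3 ketone and the ester: the ester is inert to alkenylchromium, and attack at C3 would demand a bridged bicyclo[3.3.1] transition state with the C5 arm axial. The non-basic reagent also leaves the enolisable C11 and C2 positions untouched.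

Step 16
Reactants: 23 2-(trimethylsilyl)ethyl (13E)-9α-hydroxy-3-oxolabda-7,13-dien-15-oate [(5R,9R,10S)]
Product: 24 2-(trimethylsilyl)ethyl (13E)-9α-benzoyloxy-3-oxolabda-7,13-dien-15-oate [(5R,9R,10S)]
Conditions: KN(SiMe3)2 (1.1 equiv), THF, −78 °C, 5 min; PhCOCl (1.5 equiv), −78 → −20 °C
Reagents that add atoms: benzoyl chloride, O=C(Cl)c1ccccc1
Why: In this O-acylation of a tertiary alkoxide the hindered 9α-hydroxyl, which resists amine-catalysed acylation, is deprotonated at −78 °C faster than C2–H of the ketone, and the potassium alkoxide should be captured by benzoyl chloride.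

Step 17
Reactants: 24 2-(trimethylsilyl)ethyl (13E)-9α-benzoyloxy-3-oxolabda-7,13-dien-15-oate [(5R,9R,10S)]
Product: 25 2-(trimethylsilyl)ethyl (13E)-9α-benzoyloxy-3β-hydroxylabda-7,13-dien-15-oate [(3S,5S,9R,10S)]
Conditions: NaBH4, MeOH/THF, −20 → 0 °C
Reagents that add atoms: none
Why: In this hydride reduction of a 4,4-dimethyl-3-ketone of a trans-decalin, borohydride should attack axially from the α face, away from the 4β-axial methyl group, and give the equatorial 3β-alcohol (3S) without reducing the esters.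

Step 18
Reactants: 25 2-(trimethylsilyl)ethyl (13E)-9α-benzoyloxy-3β-hydroxylabda-7,13-dien-15-oate [(3S,5S,9R,10S)]
Product: 26 (13E)-9α-benzoyloxy-3β-hydroxylabda-7,13-dien-15-oic acid [(3S,5S,9R,10S)]
Conditions: Bu4NF (3 equiv), THF, 0 °C → rt; 10% aq. citric acid work-up
Reagents that add atoms: none
Why: Fluoride-induced fragmentation of the 2-(trimethylsilyl)ethyl ester (attack at silicon, loss of ethene) should free the carboxylic acid under conditions that do not hydrolyse the hindered tertiary benzoate.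

**Compound list**

1 | but-3-en-2-one | CC(=O)C=C | starting material
2 | 2-(triisopropylsilyloxy)buta-1,3-diene | C=CC(=C)O[Si](C(C)C)(C(C)C)C(C)C | intermediate
3 | 3-(tert-butyldimethylsilyloxy)propanal | CC(C)(C)[Si](C)(C)OCCC=O | starting material
4 | 2-(triphenylphosphoranylidene)propanal | CC(C=O)=P(c1ccccc1)(c1ccccc1)c1ccccc1 | starting material
5 | (E)-5-(tert-butyldimethylsilyloxy)-2-methylpent-2-enal | O=C/C(C)=C/CCO[Si](C)(C)C(C)(C)C | intermediate
6 | (1S,6S)-6-[2-(tert-butyldimethylsilyloxy)ethyl]-1-methyl-4-(triisopropylsilyloxy)cyclohex-3-ene-1-carbaldehyde | CC(C)(C)[Si](C)(C)OCC[C@H]1CC(O[Si](C(C)C)(C(C)C)C(C)C)=CC[C@]1(C)C=O | intermediate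
7 | tert-butyl(2-{(1S,6R)-6-ethenyl-6-methyl-3-(triisopropylsilyloxy)cyclohex-3-en-1-yl}ethoxy)dimethylsilane | CC(C)(C)[Si](C)(C)OCC[C@H]1CC(O[Si](C(C)C)(C(C)C)C(C)C)=CC[C@]1(C)C=C | intermediate
8 | (4R,5S)-5-[2-(tert-butyldimethylsilyloxy)ethyl]-4-ethenyl-4-methylcyclohex-2-en-1-one | CC(C)(C)[Si](C)(C)OCC[C@H]1CC(=O)C=C[C@]1(C)C=C | intermediate
9 | (4S,5S)-5-[2-(tert-butyldimethylsilyloxy)ethyl]-4-ethenyl-4,6-dimethylcyclohex-2-en-1-one, both C6 epimers (not isolated) | CC(C)(C)[Si](C)(C)OCC[C@H]1C(C)C(=O)C=C[C@]1(C)C=C | intermediate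
10 | (4S,5R)-5-[2-(tert-butyldimethylsilyloxy)ethyl]-4-ethenyl-4,6,6-trimethylcyclohex-2-en-1-one | CC(C)(C)[Si](C)(C)OCC[C@H]1C(C)(C)C(=O)C=C[C@]1(C)C=C | intermediate
11 | (4S,5S)-4-acetyl-5-[2-(tert-butyldimethylsilyloxy)ethyl]-4,6,6-trimethylcyclohex-2-en-1-one | CC(C)(C)[Si](C)(C)OCC[C@H]1C(C)(C)C(=O)C=C[C@]1(C)C(C)=O | intermediate
12 | 3-methylbut-2-enoic acid | CC(C)=CC(=O)O | starting material
13 | 2-(trimethylsilyl)ethanol | C[Si](C)(C)CCO | starting material
14 | 2-(trimethylsilyl)ethyl 3-methylbut-2-enoate | CC(C)=CC(=O)OCC[Si](C)(C)C | intermediate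
15 | 2-(trimethylsilyl)ethyl (E)-4-bromo-3-methylbut-2-enoate | BrC/C(C)=C/C(=O)OCC[Si](C)(C)C | intermediate
16 | lithium enolate of 11 at the acetyl group (C9–O–Li, C9=C11) (not isolated) | CC(C)(C)[Si](C)(C)OCC[C@H]1C(C)(C)C(=O)C=C[C@]1(C)C(=C)O[Li] | intermediate
17 | 2-(trimethylsilyl)ethyl (E)-6-[(1S,6S)-6-[2-(tert-butyldimethylsilyloxy)ethyl]-1,5,5-trimethyl-4-oxocyclohex-2-en-1-yl]-3-methyl-6-oxohex-2-enoate | CC(C)(C)[Si](C)(C)OCC[C@H]1C(C)(C)C(=O)C=C[C@]1(C)C(=O)CC/C(C)=C/C(=O)OCC[Si](C)(C)C | intermediate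
18 | 2-(trimethylsilyl)ethyl (E)-6-[(1S,2S)-2-[2-(tert-butyldimethylsilyloxy)ethyl]-1,3,3-trimethyl-4-oxocyclohexyl]-3-methyl-6-oxohex-2-enoate | CC(C)(C)[Si](C)(C)OCC[C@H]1C(C)(C)C(=O)CC[C@]1(C)C(=O)CC/C(C)=C/C(=O)OCC[Si](C)(C)C | intermediate
19 | 2-(trimethylsilyl)ethyl (E)-6-[(1S,2S)-2-(2-hydroxyethyl)-1,3,3-trimethyl-4-oxocyclohexyl]-3-methyl-6-oxohex-2-enoate | OCC[C@H]1C(C)(C)C(=O)CC[C@]1(C)C(=O)CC/C(C)=C/C(=O)OCC[Si](C)(C)C | intermediate
20 | 2-(trimethylsilyl)ethyl (E)-3-methyl-6-oxo-6-[(1S,2S)-1,3,3-trimethyl-4-oxo-2-(2-oxoethyl)cyclohexyl]hex-2-enoate | O=CC[C@H]1C(C)(C)C(=O)CC[C@]1(C)C(=O)CC/C(C)=C/C(=O)OCC[Si](C)(C)C | intermediate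
21 | 2-(trimethylsilyl)ethyl (E)-6-[(1S,2S)-2-[(Z)-3-iodobut-2-en-1-yl]-1,3,3-trimethyl-4-oxocyclohexyl]-3-methyl-6-oxohex-2-enoate | C/C(I)=C/C[C@H]1C(C)(C)C(=O)CC[C@]1(C)C(=O)CC/C(C)=C/C(=O)OCC[Si](C)(C)C | intermediate
22 | alkenylchromium dichloride from 21 (trivalent chromium on C8 in place of iodine, Z geometry kept) (not isolated) | C/C([Cr](Cl)Cl)=C/C[C@H]1C(C)(C)C(=O)CC[C@]1(C)C(=O)CC/C(C)=C/C(=O)OCC[Si](C)(C)C | intermediate
23 | 2-(trimethylsilyl)ethyl (13E)-9α-hydroxy-3-oxolabda-7,13-dien-15-oate, (5R,9R,10S) | CC1=CC[C@H]2C(C)(C)C(=O)CC[C@]2(C)[C@]1(CC/C(C)=C/C(=O)OCC[Si](C)(C)C)O | intermediate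
24 | 2-(trimethylsilyl)ethyl (13E)-9α-benzoyloxy-3-oxolabda-7,13-dien-15-oate, (5R,9R,10S) | CC1=CC[C@H]2C(C)(C)C(=O)CC[C@]2(C)[C@]1(CC/C(C)=C/C(=O)OCC[Si](C)(C)C)OC(=O)c1ccccc1 | intermediate
25 | 2-(trimethylsilyl)ethyl (13E)-9α-benzoyloxy-3β-hydroxylabda-7,13-dien-15-oate, (3S,5S,9R,10S) | CC1=CC[C@H]2C(C)(C)[C@@H](O)CC[C@]2(C)[C@]1(CC/C(C)=C/C(=O)OCC[Si](C)(C)C)OC(=O)c1ccccc1 | intermediate
26 | (13E)-9α-benzoyloxy-3β-hydroxylabda-7,13-dien-15-oic acid, (3S,5S,9R,10S) | CC1=CC[C@H]2C(C)(C)[C@@H](O)CC[C@]2(C)[C@]1(CC/C(C)=C/C(=O)O)OC(=O)c1ccccc1 | target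

**Step count**

Total: 18 steps. Longest linear sequence: 15 steps (steps 2–7 and 10–18 from aldehyde 3; the same length from 1 through steps 1, 3–7 and 10–18).

**Steps most likely to fail**

1. Step 15. The alkenylchromium may add too slowly to the hindered α-quaternary ketone, so that protonolysis of the carbon–chromium bond takes over. The fallback sets out from 21 and comes back at 24. Iodine–lithium exchange with t-BuLi (2.1 equiv) in THF/Et2O/pentane at −100 °C, which outruns carbonyl addition at this temperature, triggers a polar anionic cyclisation of the intramolecular Barbier type. This should give the lithium 9α-olate F1, which is the lithium alkoxide of 23. F1 is acylated in the same flask with benzoyl chloride (−100 → −20 °C) to give 24, so the fallback replaces both the chromium-mediated closure and the separate acylation of step 16.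

2. Step 3. The trisubstituted enal may react too slowly or with too little face discrimination under the chiral catalyst, or 1,2-addition of the silyl enol ether to the activated formyl group may compete. The fallback sets out from 5 and 2 and comes back at 6, moving stereocontrol from the catalyst to a classical resolution. Cycloaddition promoted by the achiral Lewis acid MeAlCl2 (CH2Cl2, −78 °C) should give 6 together with its (1R,6R)-enantiomer F2 as the racemate. Condensation of this mixture with (1R,2R)-N,N'-dimethyl-1,2-diphenylethane-1,2-diamine (molecular sieves, Et2O) gives two diastereomers, the (1S,6S)-imidazolidine F3 from 6 and the (1R,6R)-imidazolidine F4 from the enantiomer F2. The two imidazolidines F3 and F4 are separated by chromatography, and mild hydrolysis of F3 (AcOH/NaOAc buffer, THF/H2O, 0 °C) returns enantiopure 6.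

3. Step 16. Proton transfer from C2–H of the C3 ketone to the hindered alkoxide may compete with the slow O-acylation, which would lead to enol benzoate formation. The fallback sets out from 23 and comes back at 26. NaBH4 (MeOH/THF, −20 °C) first reduces the C3 ketone to the 3β,9α-diol ester F5 with the same facial sense as in step 17. Et3SiCl/imidazole silylates only the secondary hydroxyl of F5 and gives the 3-triethylsilyl ether F6, in which the tertiary 9α-hydroxyl stays free. KN(SiMe3)2 and then benzoyl chloride, now without an enolisable ketone, convert F6 into the 9-benzoate 3-triethylsilyl ether F7. Bu4NF removes the triethylsilyl group and the 2-(trimethylsilyl)ethyl ester of F7 together and gives 26.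

**Further compounds**

F1 | step 15 | lithium alkoxide of 23 (lithium (13E)-3-oxo-15-[2-(trimethylsilyl)ethoxy]-15-oxolabda-7,13-dien-9α-olate) | CC1=CC[C@H]2C(C)(C)C(=O)CC[C@]2(C)[C@]1(CC/C(C)=C/C(=O)OCC[Si](C)(C)C)O[Li]
F2 | step 3 | (1R,6R)-6-[2-(tert-butyldimethylsilyloxy)ethyl]-1-methyl-4-(triisopropylsilyloxy)cyclohex-3-ene-1-carbaldehyde (enantiomer of 6, formed with 6 as the racemate) | CC(C)(C)[Si](C)(C)OCC[C@@H]1CC(O[Si](C(C)C)(C(C)C)C(C)C)=CC[C@@]1(C)C=O
F3 | step 3 | (4R,5R)-2-[(1S,6S)-6-[2-(tert-butyldimethylsilyloxy)ethyl]-1-methyl-4-(triisopropylsilyloxy)cyclohex-3-en-1-yl]-1,3-dimethyl-4,5-diphenylimidazolidine | CC(C)(C)[Si](C)(C)OCC[C@H]1CC(O[Si](C(C)C)(C(C)C)C(C)C)=CC[C@]1(C)C1N(C)[C@H](c2ccccc2)[C@@H](c2ccccc2)N1C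
F4 | step 3 | (4R,5R)-2-[(1R,6R)-6-[2-(tert-butyldimethylsilyloxy)ethyl]-1-methyl-4-(triisopropylsilyloxy)cyclohex-3-en-1-yl]-1,3-dimethyl-4,5-diphenylimidazolidine | CC(C)(C)[Si](C)(C)OCC[C@@H]1CC(O[Si](C(C)C)(C(C)C)C(C)C)=CC[C@@]1(C)C1N(C)[C@H](c2ccccc2)[C@@H](c2ccccc2)N1C
F5 | step 16 | 2-(trimethylsilyl)ethyl (13E)-3β,9α-dihydroxylabda-7,13-dien-15-oate, (3S,5S,9R,10S) | CC1=CC[C@H]2C(C)(C)[C@@H](O)CC[C@]2(C)[C@]1(CC/C(C)=C/C(=O)OCC[Si](C)(C)C)O
F6 | step 16 | 2-(trimethylsilyl)ethyl (13E)-9α-hydroxy-3β-(triethylsilyloxy)labda-7,13-dien-15-oate | CC1=CC[C@H]2C(C)(C)[C@@H](O[Si](CC)(CC)CC)CC[C@]2(C)[C@]1(CC/C(C)=C/C(=O)OCC[Si](C)(C)C)O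
F7 | step 16 | 2-(trimethylsilyl)ethyl (13E)-9α-benzoyloxy-3β-(triethylsilyloxy)labda-7,13-dien-15-oate | CC1=CC[C@H]2C(C)(C)[C@@H](O[Si](CC)(CC)CC)CC[C@]2(C)[C@]1(CC/C(C)=C/C(=O)OCC[Si](C)(C)C)OC(=O)c1ccccc1
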